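## Retrosynthetic overview

1. The (Z)-coumarate is cut at the C=C bond and the C15–O ester bond (Still–Gennari olefination of a C15 phosphonoacetate), leaving 2α-silyloxy-labd-7-en-15-ol.
2. The C8 methyl and the C7=C8 bond come from an 8-enol triflate of a 17-nor-8-ketone, reached from a C6 ketone by Wharton 1,3-carbonyl transposition; the equatorial 2α-OH comes from dissolving-metal reduction of a C2 ketone.
3. Ring A is cut at C1–C10 and C4–C5 by a [4+2] disconnection into 2-silyloxy-4-methylpenta-1,3-diene (from mesityl oxide) and the C5=C10 bond of a ring B 3-methylcyclohex-2-enone that already carries the C9 side chain. The enabling feature is that in ring A the oxygen sits on C2, "para" to C5 and flanked by C1H2 and C3H2, with the gem-dimethyl carbon C4 next to C5; C1–C2(O)–C3–C4(CH3)2 is thus a mesityl oxide unit, and ring A is the retron of a 2-silyloxydiene cycloadduct once C6 is raised to a ketone.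
4. The ring B enone comes from an organocatalytic Michael/aldol annulation of a C7 aldehyde with methyl vinyl ketone (sets C9), followed by β-methylation/dehydrogenation (C10 methyl); the aldehyde comes from (S)-citronellol (C13).
5. Ring order: ring B first (step 4), ring A second (step 7).

Key step: step 7

Remark: labdane numbering is used for all bicyclic compounds (C1–C10 ring carbons, C11–C15 side chain, C17 the methyl on C8, "17-nor" without it; β is the face of the C10 methyl); N-tert-butylbenzenesulfinimidoyl chloride and bis(2,2,2-trifluoroethyl)phosphonoacetic acid are taken as purchased reagents.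

## Route

Step 1
Reactants: 1 (S)-citronellol; 2 pivaloyl chloride
Product: 3 (3S)-3,7-dimethyloct-6-en-1-yl pivalate
Conditions: PivCl, pyridine, DMAP (cat.), CH2Cl2, 0 °C to rt
Reagents that add atoms: pivaloyl chloride, CC(C)(C)C(Cl)=O
Why: O-acylation of the primary alcohol gives a pivalate that should survive ozone, ylides, cuprates and Lewis acids and is removed later in the dissolving-metal step; C13 comes unchanged from the chiral pool.

Step 2
Reactants: 3 (3S)-3,7-dimethyloct-6-en-1-yl pivalate; 4 ozone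
Product: 6 (3S)-3-methyl-6-oxohexyl pivalate, via ozonide 5 (not isolated)
Conditions: O3, CH2Cl2, −78 °C; then PPh3, −78 °C to rt
Reagents that add atoms: ozone, [O-][O+]=O
Why: ozonolysis with reductive work-up cleaves the only C=C bond and leaves the aldehyde carbon that becomes C9.

Step 3
Reactants: 6 (3S)-3-methyl-6-oxohexyl pivalate; 7 (methoxymethyl)triphenylphosphonium chloride; 8 water
Product: 10 (3S)-3-methyl-7-oxoheptyl pivalate, via enol ether 9 (not isolated)
Conditions: 7, KN(SiMe3)2, THF, −78 to 0 °C; then 2 M HCl (aq), rt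
Reagents that add atoms: (methoxymethyl)triphenylphosphonium chloride, [Cl-].COC[P+](c1ccccc1)(c1ccccc1)c1ccccc1; water, O
Why: Wittig methoxymethylenation followed by enol ether hydrolysis is the standard one-carbon homologation of an aldehyde and supplies C10.

Step 4
Reactants: 10 (3S)-3-methyl-7-oxoheptyl pivalate; 11 methyl vinyl ketone
Product: 13 (4S)-4-[(3S)-3-methyl-5-(pivaloyloxy)pentyl]cyclohex-2-en-1-one, via keto aldehyde 12 (not isolated)
Conditions: (R)-α,α-diphenylprolinol trimethylsilyl ether (10 mol%), ethyl 3,4-dihydroxybenzoate (20 mol%), neat, 4 °C; then LiOH, i-PrOH, rt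
Reagents that add atoms: methyl vinyl ketone, C=CC(C)=O
Why: enamine-catalysed Michael addition of the aldehyde to the enone followed by intramolecular aldol condensation (organocatalytic Robinson-type annulation) closes ring B; the (R)-catalyst shields one face of the (E)-enamine so that C9 should form in the (S) configuration, independent of the remote C13 centre.

Step 5
Reactants: 13 (4S)-4-[(3S)-3-methyl-5-(pivaloyloxy)pentyl]cyclohex-2-en-1-one; 14 lithium dimethylcuprate
Product: 16 (4S)-3-methyl-4-[(3S)-3-methyl-5-(pivaloyloxy)pentyl]cyclohex-2-en-1-one, via lithium enolate 15 (not isolated)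
Conditions: Me2CuLi, Et2O, −78 °C; then N-tert-butylbenzenesulfinimidoyl chloride, THF, −78 °C to rt
Reagents that add atoms: lithium dimethylcuprate, [Li+].C[Cu-]C
Why: conjugate methylation (trans to the C9 chain) and one-pot dehydrogenation of the resulting enolate with the sulfinimidoyl chloride (Mukaiyama dehydrogenation) reinstate the enone with the C10 methyl in place; the transient C10 centre is erased and C9 is not touched.

Step 6
Reactants: 17 mesityl oxide; 18 tert-butyldimethylsilyl chloride
Product: 20 tert-butyl(dimethyl)[(4-methylpenta-1,3-dien-2-yl)oxy]silane, via lithium dienolate 19 (not isolated)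
Conditions: LiN(i-Pr)2, THF, −78 °C; then TBSCl, DMPU, −78 °C to rt
Reagents that add atoms: tert-butyldimethylsilyl chloride, CC(C)(C)[Si](C)(C)Cl
Why: kinetic deprotonation of the enone at its α′-methyl group and O-silylation give the cross-conjugated 2-silyloxydiene.

Step 7
Reactants: 16 (4S)-3-methyl-4-[(3S)-3-methyl-5-(pivaloyloxy)pentyl]cyclohex-2-en-1-one; 20 tert-butyl(dimethyl)[(4-methylpenta-1,3-dien-2-yl)oxy]silane
Product: 21 2-(tert-butyldimethylsilyloxy)-6-oxo-17-nor-5β-labd-2-en-15-yl pivalate (cis-fused adduct; 10β-CH3; 9β side chain)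
Conditions: 20 (3 equiv), AlBr3/AlMe3 (10:1, 0.3 equiv), toluene/CH2Cl2, −20 to 0 °C; pyridine, then NaHCO3 (aq)
Reagents that add atoms: tert-butyl(dimethyl)[(4-methylpenta-1,3-dien-2-yl)oxy]silane, C=C(O[Si](C)(C)C(C)(C)C)C=C(C)C
Why: The AlBr3/AlMe3 couple binds the C6 carbonyl of 16, and the silyl enol ether terminus C1 of 20 attacks the β-carbon C10 in a strongly asynchronous [4+2] cycloaddition (at the stepwise limit a Mukaiyama–Michael addition followed by collapse of the C5 aluminium enolate onto the silyloxyallyl cation at C4), so that C1–C10 and C4–C5 form in one operation. The closest known reaction type is the mixed AlBr3/AlMe3-catalysed Diels–Alder reaction of hindered 2-silyloxydienes bearing a geminal dimethyl terminus with methyl-substituted cyclohexenones, which tolerates quaternary carbons on both partners. Ring A is closed by intermolecular [4+2] annulation onto ring B (in the stepwise picture the second bond forms by 6-endo-trig Michael-type closure). C10 is controlled by the C9 stereocentre: allylic 1,2-strain with the C10 methyl holds the side chain pseudoaxial, so C1 adds to the opposite (α) face and the methyl ends up β, cis to the side chain; C5 follows from suprafacial addition (cis fusion, 5β-H) and is corrected in step 8, and C4 is not stereogenic. The step needs "para" regioselectivity, secured by the polarity match between the nucleophilic C1 and the electrophilic C10, and π-facial selectivity, secured by the C9 substituent.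

Step 8
Reactants: 21 2-(tert-butyldimethylsilyloxy)-6-oxo-17-nor-5β-labd-2-en-15-yl pivalate
Product: 23 2,6-dioxo-17-nor-5α-labdan-15-yl pivalate (trans-fused), via cis-dione 22 (not isolated)
Conditions: 1 M HCl (aq), THF, rt; then K2CO3, MeOH, rt
Reagents that add atoms: none
Why: hydrolysis of the silyl enol ether unveils the C2 ketone, and mild base equilibration through the C6 enolate should epimerise C5 to the trans-fused decalin (5α-H), which avoids the axial C4 quaternary carbon that the cis isomer must place over ring B.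

Step 9
Reactants: 23 2,6-dioxo-17-nor-5α-labdan-15-yl pivalate
Product: 24 17-nor-5α-labdane-2α,6α,15-triol
Conditions: Li, NH3 (l), THF, EtOH, −78 to −33 °C; then NH4Cl
Reagents that add atoms: none
Why: dissolving-metal reduction under thermodynamic control should give the equatorial 2α-alcohol (hydride reagents would enter from the open α-face and give the axial 2β-alcohol, since the β-face of C2 is blocked by the axial methyls on C4 and C10), while the C6 ketone is reduced and the pivalate is cleaved (Bouveault–Blanc) in the same operation; the C6 configuration is immaterial because C6 is reoxidised in step 11.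

Step 10
Reactants: 24 17-nor-5α-labdane-2α,6α,15-triol; 18 tert-butyldimethylsilyl chloride
Product: 25 2α,15-bis(tert-butyldimethylsilyloxy)-17-nor-5α-labdan-6α-ol
Conditions: TBSCl (2.3 equiv), imidazole, DMF, 0 °C to rt
Reagents that add atoms: tert-butyldimethylsilyl chloride, CC(C)(C)[Si](C)(C)Cl
Why: silylation of the primary C15 and the unhindered equatorial C2 hydroxyl should be much faster than that of the C6 hydroxyl, which is shielded by C5 and the peri 4α-methyl group.

Step 11
Reactants: 25 2α,15-bis(tert-butyldimethylsilyloxy)-17-nor-5α-labdan-6α-ol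
Product: 27 2α,15-bis(tert-butyldimethylsilyloxy)-17-nor-5α-labd-7-en-6-one, via 6-ketone 26 (not isolated)
Conditions: IBX (4 equiv), DMSO/fluorobenzene, 70 °C
Reagents that add atoms: none
Why: IBX oxidises the secondary alcohol to the ketone and then dehydrogenates it (Nicolaou IBX dehydrogenation); only C7–C8 can be desaturated because C5 has no β-hydrogen (C4 and C10 are quaternary).

Step 12
Reactants: 27 2α,15-bis(tert-butyldimethylsilyloxy)-17-nor-5α-labd-7-en-6-one; 28 hydrogen peroxide
Product: 29 7α,8α-epoxy-2α,15-bis(tert-butyldimethylsilyloxy)-17-nor-5α-labdan-6-one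
Conditions: 30% H2O2, NaOH (cat.), MeOH/THF, 0 °C
Reagents that add atoms: hydrogen peroxide, OO
Why: Weitz–Scheffer nucleophilic epoxidation of the enone, with attack expected on the α-face away from the axial C10 methyl; both new centres are removed again in steps 13 and 14.

Step 13
Reactants: 29 7α,8α-epoxy-2α,15-bis(tert-butyldimethylsilyloxy)-17-nor-5α-labdan-6-one
Product: 30 2α,15-bis(tert-butyldimethylsilyloxy)-17-nor-5α-labd-6-en-8α-ol
Conditions: N2H4·H2O, AcOH (cat.), MeOH, 0 °C to rt
Reagents that add atoms: none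
Why: Wharton transposition: the epoxy hydrazone fragments with loss of N2 to the C6=C7 alkene and the C8 alkoxide, so C6 is deoxygenated and the oxygen moves to C8.

Step 14
Reactants: 30 2α,15-bis(tert-butyldimethylsilyloxy)-17-nor-5α-labd-6-en-8α-ol
Product: 31 2α,15-bis(tert-butyldimethylsilyloxy)-17-nor-5α-labd-6-en-8-one
Conditions: Dess–Martin periodinane, NaHCO3, CH2Cl2, 0 °C to rt
Reagents that add atoms: none
Why: buffered Dess–Martin oxidation of the allylic alcohol gives the enone under conditions that should not epimerise C9.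

Step 15
Reactants: 31 2α,15-bis(tert-butyldimethylsilyloxy)-17-nor-5α-labd-6-en-8-one; 32 N-phenylbis(trifluoromethanesulfonimide)
Product: 34 2α,15-bis(tert-butyldimethylsilyloxy)-17-nor-5α-labd-7-en-8-yl trifluoromethanesulfonate, via lithium enolate 33 (not isolated)
Conditions: LiBH(s-Bu)3, THF, −78 °C; then PhNTf2, −78 to 0 °C
Reagents that add atoms: N-phenylbis(trifluoromethanesulfonimide), O=S(=O)(N(c1ccccc1)S(=O)(=O)C(F)(F)F)C(F)(F)F
Why: conjugate reduction of the β-unsubstituted cyclohexenone with the bulky borohydride gives the C7=C8 enolate regiospecifically, and O-triflation fixes the double bond at C7–C8.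

Step 16
Reactants: 34 2α,15-bis(tert-butyldimethylsilyloxy)-17-nor-5α-labd-7-en-8-yl trifluoromethanesulfonate; 35 methylmagnesium bromide
Product: 36 2α,15-bis(tert-butyldimethylsilyloxy)labd-7-ene
Conditions: MeMgBr, Fe(acac)3 (5 mol%), THF/NMP, −30 to 0 °C
Reagents that add atoms: methylmagnesium bromide, C[Mg]Br
Why: iron-catalysed cross-coupling of the alkenyl triflate with the methyl Grignard reagent installs the C8 methyl with the double bond held at C7–C8.

Step 17
Reactants: 36 2α,15-bis(tert-butyldimethylsilyloxy)labd-7-ene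
Product: 37 2α-(tert-butyldimethylsilyloxy)labd-7-en-15-ol
Conditions: PPTS, EtOH, rt
Reagents that add atoms: none
Why: acid-catalysed ethanolysis removes the primary silyl ether much faster than the secondary one at C2 and is too mild to move the C7=C8 bond.

Step 18
Reactants: 37 2α-(tert-butyldimethylsilyloxy)labd-7-en-15-ol; 38 bis(2,2,2-trifluoroethyl)phosphonoacetic acid
Product: 39 2α-(tert-butyldimethylsilyloxy)labd-7-en-15-yl bis(2,2,2-trifluoroethyl)phosphonoacetate
Conditions: EDC·HCl, DMAP (cat.), CH2Cl2, 0 °C to rt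
Reagents that add atoms: bis(2,2,2-trifluoroethyl)phosphonoacetic acid, OC(=O)CP(=O)(OCC(F)(F)F)OCC(F)(F)F
Why: carbodiimide (Steglich-type) esterification of the only free, primary alcohol.

Step 19
Reactants: 39 2α-(tert-butyldimethylsilyloxy)labd-7-en-15-yl bis(2,2,2-trifluoroethyl)phosphonoacetate; 40 4-(tert-butyldimethylsilyloxy)benzaldehyde
Product: 42 2α-(tert-butyldimethylsilyloxy)labd-7-en-15-yl (Z)-3-[4-(tert-butyldimethylsilyloxy)phenyl]prop-2-enoate, via potassium phosphonate carbanion 41 (not isolated)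
Conditions: KN(SiMe3)2, 18-crown-6, THF, −78 °C; then 40, −78 °C, dark
Reagents that add atoms: 4-(tert-butyldimethylsilyloxy)benzaldehyde, O=Cc1ccc(O[Si](C)(C)C(C)(C)C)cc1
Why: Still–Gennari variant of the Horner–Wadsworth–Emmons reaction: the electron-poor bis(trifluoroethyl) phosphonate with a dissociated potassium counter-ion eliminates fast from the kinetic adduct and should give the (Z)-cinnamate.

Step 20
Reactants: 42 2α-(tert-butyldimethylsilyloxy)labd-7-en-15-yl (Z)-3-[4-(tert-butyldimethylsilyloxy)phenyl]prop-2-enoate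
Product: 43 2α-hydroxylabd-7-en-15-yl (Z)-3-(4-hydroxyphenyl)prop-2-enoate (CNP0301213.1)
Conditions: HF·pyridine, pyridine, THF, 0 °C to rt, dark
Reagents that add atoms: none
Why: buffered fluoride-mediated cleavage of the aryl and the secondary alkyl silyl ether, under conditions that should leave the ester and the light-sensitive (Z)-alkene untouched.

## Compound list

1 | (S)-citronellol, (3S)-3,7-dimethyloct-6-en-1-ol | CC(C)=CCC[C@H](C)CCO | starting material
2 | pivaloyl chloride | CC(C)(C)C(Cl)=O | starting material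
3 | (3S)-3,7-dimethyloct-6-en-1-yl pivalate | CC(C)=CCC[C@H](C)CCOC(=O)C(C)(C)C | intermediate
4 | ozone | [O-][O+]=O | starting material
5 | (3S)-5-(5,5-dimethyl-1,2,4-trioxolan-3-yl)-3-methylpentyl pivalate (ozonide) | CC1(C)OOC(CC[C@H](C)CCOC(=O)C(C)(C)C)O1 | intermediate (not isolated)
6 | (3S)-3-methyl-6-oxohexyl pivalate | O=CCC[C@H](C)CCOC(=O)C(C)(C)C | intermediate
7 | (methoxymethyl)triphenylphosphonium chloride | [Cl-].COC[P+](c1ccccc1)(c1ccccc1)c1ccccc1 | starting material
8 | water | O | starting material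
9 | (3S)-7-methoxy-3-methylhept-6-en-1-yl pivalate (E/Z mixture) | COC=CCC[C@H](C)CCOC(=O)C(C)(C)C | intermediate (not isolated)
10 | (3S)-3-methyl-7-oxoheptyl pivalate | O=CCCC[C@H](C)CCOC(=O)C(C)(C)C | intermediate
11 | methyl vinyl ketone | C=CC(C)=O | starting material
12 | (3S,6S)-6-formyl-3-methyl-9-oxodecyl pivalate | O=C[C@H](CCC(C)=O)CC[C@H](C)CCOC(=O)C(C)(C)C | intermediate (not isolated)
13 | (4S)-4-[(3S)-3-methyl-5-(pivaloyloxy)pentyl]cyclohex-2-en-1-one | O=C1C=C[C@@H](CC[C@H](C)CCOC(=O)C(C)(C)C)CC1 | intermediate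
14 | lithium dimethylcuprate | [Li+].C[Cu-]C | starting material
15 | lithium (3R,4S)-3-methyl-4-[(3S)-3-methyl-5-(pivaloyloxy)pentyl]cyclohex-1-en-1-olate | [Li+].[O-]C1=C[C@H](C)[C@@H](CC[C@H](C)CCOC(=O)C(C)(C)C)CC1 | intermediate (not isolated)
16 | (4S)-3-methyl-4-[(3S)-3-methyl-5-(pivaloyloxy)pentyl]cyclohex-2-en-1-one | O=C1C=C(C)[C@@H](CC[C@H](C)CCOC(=O)C(C)(C)C)CC1 | intermediate
17 | mesityl oxide | CC(C)=CC(C)=O | starting material
18 | tert-butyldimethylsilyl chloride | CC(C)(C)[Si](C)(C)Cl | starting material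
19 | lithium 4-methylpenta-1,3-dien-2-olate | [Li+].[O-]C(=C)C=C(C)C | intermediate (not isolated)
20 | tert-butyl(dimethyl)[(4-methylpenta-1,3-dien-2-yl)oxy]silane | C=C(O[Si](C)(C)C(C)(C)C)C=C(C)C | intermediate
21 | 2-(tert-butyldimethylsilyloxy)-6-oxo-17-nor-5β-labd-2-en-15-yl pivalate (cis-fused) | C1CC(=O)[C@@H]2C(C)(C)C=C(O[Si](C)(C)C(C)(C)C)C[C@]2(C)[C@H]1CC[C@H](C)CCOC(=O)C(C)(C)C | intermediate
22 | 2,6-dioxo-17-nor-5β-labdan-15-yl pivalate (cis-fused) | C1CC(=O)[C@@H]2C(C)(C)CC(=O)C[C@]2(C)[C@H]1CC[C@H](C)CCOC(=O)C(C)(C)C | intermediate (not isolated)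
23 | 2,6-dioxo-17-nor-5α-labdan-15-yl pivalate (trans-fused) | C1CC(=O)[C@H]2C(C)(C)CC(=O)C[C@]2(C)[C@H]1CC[C@H](C)CCOC(=O)C(C)(C)C | intermediate
24 | 17-nor-5α-labdane-2α,6α,15-triol | C1C[C@H](O)[C@H]2C(C)(C)C[C@H](O)C[C@]2(C)[C@H]1CC[C@H](C)CCO | intermediate
25 | 2α,15-bis(tert-butyldimethylsilyloxy)-17-nor-5α-labdan-6α-ol | C1C[C@H](O)[C@H]2C(C)(C)C[C@H](O[Si](C)(C)C(C)(C)C)C[C@]2(C)[C@H]1CC[C@H](C)CCO[Si](C)(C)C(C)(C)C | intermediate
26 | 2α,15-bis(tert-butyldimethylsilyloxy)-17-nor-5α-labdan-6-one | C1CC(=O)[C@H]2C(C)(C)C[C@H](O[Si](C)(C)C(C)(C)C)C[C@]2(C)[C@H]1CC[C@H](C)CCO[Si](C)(C)C(C)(C)C | intermediate (not isolated)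
27 | 2α,15-bis(tert-butyldimethylsilyloxy)-17-nor-5α-labd-7-en-6-one | C1=CC(=O)[C@H]2C(C)(C)C[C@H](O[Si](C)(C)C(C)(C)C)C[C@]2(C)[C@H]1CC[C@H](C)CCO[Si](C)(C)C(C)(C)C | intermediate
28 | hydrogen peroxide | OO | starting material
29 | 7α,8α-epoxy-2α,15-bis(tert-butyldimethylsilyloxy)-17-nor-5α-labdan-6-one | [C@@H]12O[C@@H]1C(=O)[C@H]3C(C)(C)C[C@H](O[Si](C)(C)C(C)(C)C)C[C@]3(C)[C@H]2CC[C@H](C)CCO[Si](C)(C)C(C)(C)C | intermediate
30 | 2α,15-bis(tert-butyldimethylsilyloxy)-17-nor-5α-labd-6-en-8α-ol | O[C@@H]1C=C[C@H]2C(C)(C)C[C@H](O[Si](C)(C)C(C)(C)C)C[C@]2(C)[C@H]1CC[C@H](C)CCO[Si](C)(C)C(C)(C)C | intermediate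
31 | 2α,15-bis(tert-butyldimethylsilyloxy)-17-nor-5α-labd-6-en-8-one | O=C1C=C[C@H]2C(C)(C)C[C@H](O[Si](C)(C)C(C)(C)C)C[C@]2(C)[C@H]1CC[C@H](C)CCO[Si](C)(C)C(C)(C)C | intermediate
32 | N-phenylbis(trifluoromethanesulfonimide) | O=S(=O)(N(c1ccccc1)S(=O)(=O)C(F)(F)F)C(F)(F)F | starting material
33 | lithium 2α,15-bis(tert-butyldimethylsilyloxy)-17-nor-5α-labd-7-en-8-olate | [Li+].[O-]C1=CC[C@H]2C(C)(C)C[C@H](O[Si](C)(C)C(C)(C)C)C[C@]2(C)[C@H]1CC[C@H](C)CCO[Si](C)(C)C(C)(C)C | intermediate (not isolated)
34 | 2α,15-bis(tert-butyldimethylsilyloxy)-17-nor-5α-labd-7-en-8-yl trifluoromethanesulfonate | FC(F)(F)S(=O)(=O)OC1=CC[C@H]2C(C)(C)C[C@H](O[Si](C)(C)C(C)(C)C)C[C@]2(C)[C@H]1CC[C@H](C)CCO[Si](C)(C)C(C)(C)C | intermediate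
35 | methylmagnesium bromide | C[Mg]Br | starting material
36 | 2α,15-bis(tert-butyldimethylsilyloxy)labd-7-ene | CC1=CC[C@H]2C(C)(C)C[C@H](O[Si](C)(C)C(C)(C)C)C[C@]2(C)[C@H]1CC[C@H](C)CCO[Si](C)(C)C(C)(C)C | intermediate
37 | 2α-(tert-butyldimethylsilyloxy)labd-7-en-15-ol | CC1=CC[C@H]2C(C)(C)C[C@H](O[Si](C)(C)C(C)(C)C)C[C@]2(C)[C@H]1CC[C@H](C)CCO | intermediate
38 | bis(2,2,2-trifluoroethyl)phosphonoacetic acid | OC(=O)CP(=O)(OCC(F)(F)F)OCC(F)(F)F | starting material
39 | 2α-(tert-butyldimethylsilyloxy)labd-7-en-15-yl bis(2,2,2-trifluoroethyl)phosphonoacetate | CC1=CC[C@H]2C(C)(C)C[C@H](O[Si](C)(C)C(C)(C)C)C[C@]2(C)[C@H]1CC[C@H](C)CCOC(=O)CP(=O)(OCC(F)(F)F)OCC(F)(F)F | intermediate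
40 | 4-(tert-butyldimethylsilyloxy)benzaldehyde | O=Cc1ccc(O[Si](C)(C)C(C)(C)C)cc1 | starting material
41 | potassium salt of the α-carbanion of 39 | [K+].CC1=CC[C@H]2C(C)(C)C[C@H](O[Si](C)(C)C(C)(C)C)C[C@]2(C)[C@H]1CC[C@H](C)CCOC(=O)[CH-]P(=O)(OCC(F)(F)F)OCC(F)(F)F | intermediate (not isolated)
42 | 2α-(tert-butyldimethylsilyloxy)labd-7-en-15-yl (Z)-3-[4-(tert-butyldimethylsilyloxy)phenyl]prop-2-enoate | CC1=CC[C@H]2C(C)(C)C[C@H](O[Si](C)(C)C(C)(C)C)C[C@]2(C)[C@H]1CC[C@H](C)CCOC(=O)/C=C\c1ccc(O[Si](C)(C)C(C)(C)C)cc1 | intermediate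
43 | 2α-hydroxylabd-7-en-15-yl (Z)-3-(4-hydroxyphenyl)prop-2-enoate, (2S,5S,9S,10S,13S), CNP0301213.1 | CC1=CC[C@H]2C(C)(C)C[C@H](O)C[C@]2(C)[C@H]1CC[C@H](C)CCOC(=O)/C=C\c1ccc(O)cc1 | target

## Summary

Total step count: 20.
Longest linear sequence: 19 steps (steps 1–5 and 7–20; step 6 prepares the diene separately).

Steps most likely to fail:

**Step 7 (key cycloaddition).** The β,β-disubstituted enone may not be activated enough, so that the acid-sensitive diene is consumed by protodesilylation or oligomerisation before C1–C10 bonding occurs, or the reaction may stop after the first bond. Fallback: the two bonds are made one after the other. Setting out from 16 and 20, a TiCl4-mediated Mukaiyama–Michael addition (CH2Cl2, −78 °C, aqueous work-up) would give the 1,5-diketone (3S)-3-methyl-5-[(1S,2R)-2-methyl-2-(4-methyl-2-oxopent-3-en-1-yl)-4-oxocyclohexyl]pentyl pivalate F1, in which only C1–C10 has formed. KOt-Bu (cat.) in t-BuOH/THF would then close C5 onto C4 by intramolecular Michael addition under equilibrating conditions, which should deliver the trans-fused dione directly; the route is rejoined at 23.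

**Step 13 (Wharton transposition).** Hydrazone formation at the hindered C6 carbonyl may be slow, leaving time for base- or acid-induced opening of the epoxide and decomposition. Fallback: the 1,3-transposition is done at the alcohol level. Setting out from 27, NaBH4/CeCl3·7H2O (MeOH, −40 °C) should reduce the enone from the open α-face to 2α,15-bis(tert-butyldimethylsilyloxy)-17-nor-5α-labd-7-en-6β-ol F2. Ph3SiOReO3 (cat., Et2O, 0 °C) would then equilibrate it by suprafacial 1,3-hydroxyl shift to the less congested 2α,15-bis(tert-butyldimethylsilyloxy)-17-nor-5α-labd-6-en-8β-ol F3, driven by relief of the 1,3-diaxial contacts of the 6β-oxygen with the C4 and C10 methyls. Dess–Martin oxidation of F3 gives the enone, rejoining the route at 31.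

**Step 11 (tandem oxidation–dehydrogenation).** The sequence may stall at the hindered ketone, or the silyl ethers may be eroded in hot, slightly acidic DMSO. Fallback: the two operations are separated. Setting out from 25, Dess–Martin periodinane (CH2Cl2) would give the ketone 26 as an isolated compound. LiN(i-Pr)2/Me3SiCl (THF, −78 °C) would deprotonate C7 (the C5 hydrogen is hindered) to give 2α,15-bis(tert-butyldimethylsilyloxy)-6-(trimethylsilyloxy)-17-nor-5α-labd-6-ene F4, and Pd(OAc)2 in MeCN (Saegusa–Ito oxidation) would give the enone, rejoining the route at 27.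

Further compounds
F1 | step 7 | (3S)-3-methyl-5-[(1S,2R)-2-methyl-2-(4-methyl-2-oxopent-3-en-1-yl)-4-oxocyclohexyl]pentyl pivalate | CC(C)=CC(=O)C[C@@]1(C)CC(=O)CC[C@@H]1CC[C@H](C)CCOC(=O)C(C)(C)C
F2 | step 13 | 2α,15-bis(tert-butyldimethylsilyloxy)-17-nor-5α-labd-7-en-6β-ol | C1=C[C@@H](O)[C@H]2C(C)(C)C[C@H](O[Si](C)(C)C(C)(C)C)C[C@]2(C)[C@H]1CC[C@H](C)CCO[Si](C)(C)C(C)(C)C
F3 | step 13 | 2α,15-bis(tert-butyldimethylsilyloxy)-17-nor-5α-labd-6-en-8β-ol | O[C@H]1C=C[C@H]2C(C)(C)C[C@H](O[Si](C)(C)C(C)(C)C)C[C@]2(C)[C@H]1CC[C@H](C)CCO[Si](C)(C)C(C)(C)C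
F4 | step 11 | 2α,15-bis(tert-butyldimethylsilyloxy)-6-(trimethylsilyloxy)-17-nor-5α-labd-6-ene | C1C=C(O[Si](C)(C)C)[C@H]2C(C)(C)C[C@H](O[Si](C)(C)C(C)(C)C)C[C@]2(C)[C@H]1CC[C@H](C)CCO[Si](C)(C)C(C)(C)C
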